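The route rests on cutting the C3–C4 bond of the cyclopentane ring (daucane numbering). C4 carries hydroxyl and isopropyl and is bonded to the ring methylene C3. It is therefore read as an isopropyl ketone on the fusion carbon C5, attacked by C3 after reductive polarity reversal of a primary iodide. One SmI2 Barbier closure forms the five-membered ring, completes the trans-hydroazulene and sets the fully substituted C4 carbinol, guided by a samarium chelate to the C6 acetal oxygen. The precursor is a cycloheptene with methyl and 2-iodoethyl on C1, isobutyryl on C5 and a benzyloxymethyl ether on C6. A dianionic Claisen rearrangement and ring-closing metathesis deliver it from one chiral-pool carbinol.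

Key step: step 13

Remarks on the chemistry
- Assumption: daucane numbering is used. C1 is the quaternary carbon, C2/C3 the cyclopentane CH2 groups, C4 the carbinol, C5 the fusion CH, C6 the acyloxy carbon, C7 a CH2, C8=C9 the alkene and C10 a CH2. The C1 methyl is β. The five numbered starting materials are taken as catalogue chemicals.
- Structure check: the target reads as (3R,3aS,4S,8aR). It is trans-fused, with the C1 methyl and 4-OH β, and H5, the 6-O-acyl group and the isopropyl group α.
- Precursor design, protecting group: O6 carries a benzyloxymethyl rather than a methoxymethyl acetal. The two-oxygen chelating array is the same, but the group leaves under dissolving-metal conditions. Acidic cleavage of a simple alkoxymethyl ether beside the tertiary 4-OH would risk ionisation at C4 and closure to the cyclic 4,6-formaldehyde acetal.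
- Precursor design, activator: NiI2 replaces HMPA, so samarium keeps free coordination sites for the chelate.

Step 1
Reactants: 1 pent-1-en-4-yne
Product: 4 (2E)-3-methylhexa-2,5-dien-1-ol, via alkenylalane 2 (not isolated), via lithium alanate 3 (not isolated)
Conditions: Me3Al, Cp2ZrCl2 (25 mol %), CH2Cl2, 0 °C → rt; n-BuLi, hexane/THF, −78 → 0 °C; (CH2O)n, rt
Reagents that add atoms: trimethylaluminium C[Al](C)C; formaldehyde (from paraformaldehyde) C=O
Why: Zirconium-catalysed Negishi carboalumination adds Me–Al syn, with methyl on the internal alkyne carbon, far faster than the isolated alkene reacts, and the derived alanate attacks formaldehyde with retention, which fixes the E geometry needed in step 5.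

Step 2
Reactants: 5 ethyl (3R)-4-chloro-3-hydroxybutanoate
Product: 6 ethyl [(2R)-oxiran-2-yl]acetate
Conditions: Ag2O, 1,2-dimethoxyethane, 80 °C
Reagents that add atoms: none
Why: Halophilic Ag2O drives an intramolecular Williamson (SN2) closure of the chlorohydrin without free base, so the C–O stereocentre is retained and the epoxy ester is not isomerised to the 4-hydroxycrotonate.

Step 3
Reactants: 6 ethyl [(2R)-oxiran-2-yl]acetate; 7 isopropenylmagnesium bromide
Product: 8 ethyl (3S)-3-hydroxy-5-methylhex-5-enoate
Conditions: CuI (15 mol %), THF, −40 °C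
Reagents that add atoms: none
Why: Copper-catalysed Grignard opening of a terminal epoxide is an SN2 attack at the CH2 terminus that outruns addition to the ester at −40 °C; the carbinol centre (future C6) is untouched and becomes S only because the CIP ranking of its neighbours changes.

Step 4
Reactants: 8 ethyl (3S)-3-hydroxy-5-methylhex-5-enoate; 4 (2E)-3-methylhexa-2,5-dien-1-ol
Product: 9 (2E)-3-methylhexa-2,5-dien-1-yl (3S)-3-hydroxy-5-methylhex-5-enoate
Conditions: Ti(OEt)4 (15 mol %), toluene, 100 °C, EtOH removed (4 Å sieves)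
Reagents that add atoms: none
Why: Titanate-catalysed transesterification is a neutral acyl exchange that tolerates β-hydroxy esters and allylic alcohols and is pulled to the product by removal of ethanol.

Step 5
Reactants: 9 (2E)-3-methylhexa-2,5-dien-1-yl (3S)-3-hydroxy-5-methylhex-5-enoate
Product: 11 (2S,3S)-3-hydroxy-5-methyl-2-[(3S)-3-methylhexa-1,5-dien-3-yl]hex-5-enoic acid, via dilithio dianion 10 (not isolated)
Conditions: LiN(iPr)2 (2.3 equiv), THF, −78 °C; warm to 23 → 45 °C; 1 M HCl
Reagents that add atoms: none
Why: Dianionic ester-enolate Claisen rearrangement (Ireland–Claisen family): double deprotonation gives the lithium-chelated Z(O)-enolate, the chair transition state with the E-allyl unit places C6 and the allyl arm equatorial and so fixes the C5/C1 relationship (carboxyl carbon C4 trans to the vinyl group that becomes C2–C3), and bonding anti to the methallyl substituent of the chelate ring, the sense known from Fráter–Seebach alkylations, relays the C6 configuration to C5.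

Step 6
Reactants: 11 (2S,3S)-3-hydroxy-5-methyl-2-[(3S)-3-methylhexa-1,5-dien-3-yl]hex-5-enoic acid
Product: 12 benzyloxymethyl (2S,3S)-3-(benzyloxymethoxy)-5-methyl-2-[(3S)-3-methylhexa-1,5-dien-3-yl]hex-5-enoate
Conditions: BOMCl (4 equiv), iPr2NEt (6 equiv), Bu4NI (10 mol %), CH2Cl2, 0 → 40 °C
Reagents that add atoms: benzyl chloromethyl ether ClCOCc1ccccc1
Why: O-alkylation of the carboxylate and of the hindered C6 hydroxyl by the reactive α-halo ether under amine base installs in one operation an activated ester for the later lactonisation and the chelating, reductively removable acetal on O6, with no base strong enough for retro-aldol cleavage or epimerisation.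

Step 7
Reactants: 12 benzyloxymethyl (2S,3S)-3-(benzyloxymethoxy)-5-methyl-2-[(3S)-3-methylhexa-1,5-dien-3-yl]hex-5-enoate
Product: 13 benzyloxymethyl (1S,2S,7S)-7-(benzyloxymethoxy)-2-ethenyl-2,5-dimethylcyclohept-4-ene-1-carboxylate
Conditions: second-generation Grubbs catalyst (H2IMes)(PCy3)Cl2Ru=CHPh (5 mol %), CH2Cl2 (3 mM), 40 °C
Reagents that add atoms: none
Why: In this ring-closing metathesis the catalyst loads on the unhindered allyl terminus and closes on the methallyl alkene to the trisubstituted cycloheptene with loss of ethene, whereas the vinyl group on the quaternary carbon is too hindered to load and could give only a cyclobutene with the allyl arm.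

Step 8
Reactants: 13 benzyloxymethyl (1S,2S,7S)-7-(benzyloxymethoxy)-2-ethenyl-2,5-dimethylcyclohept-4-ene-1-carboxylate
Product: 16 (4aS,9S,9aS)-9-(benzyloxymethoxy)-4a,7-dimethyl-4,4a,5,8,9,9a-hexahydrocyclohepta[c]pyran-1(3H)-one (trans-fused δ-lactone), via B-alkyl borane 14 (not isolated), via hydroxy ester 15 (not isolated)
Conditions: 9-BBN (1.5 equiv), THF, rt; 3 M NaOH, 30% H2O2, 0 °C → rt; 1 M HCl to pH 3
Reagents that add atoms: hydrogen peroxide OO
Why: Anti-Markovnikov hydroboration with bulky 9-BBN takes the monosubstituted vinyl group and leaves the trisubstituted ring alkene, peroxide oxidation gives the primary alcohol, and its oxygen displaces the activated benzyloxymethyl ester, the trans pseudo-equatorial C1 chain and C5 carboxyl closing the δ-lactone (lactonisation).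

Step 9
Reactants: 16 trans-fused δ-lactone
Product: 17 (4aS,9S,9aS)-9-(benzyloxymethoxy)-4a,7-dimethyl-1,3,4,4a,5,8,9,9a-octahydrocyclohepta[c]pyran-1-ol (lactol, anomer mixture)
Conditions: iBu2AlH (1.1 equiv), CH2Cl2, −78 °C
Reagents that add atoms: none
Why: Partial lactone reduction with one equivalent of iBu2AlH stops at the aluminium lactolate, which is stable at −78 °C, and the acetal, the alkene and the stereocentres are inert.

Step 10
Reactants: 17 lactol; 18 isopropylmagnesium chloride
Product: 19 6α-(benzyloxymethoxy)-3,4-secodauc-8-ene-3,4-diol (ring stereocentres as in 16, both C4 epimers)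
Conditions: 18 (4 equiv), LaCl3·2LiCl (30 mol %), THF, −20 → 0 °C
Reagents that add atoms: none
Why: Grignard addition to a lactol: the first equivalent deprotonates the hemiacetal, the ring-opened alkoxy aldehyde is captured by the second, the lanthanum salt favouring 1,2-addition over β-hydride transfer and enolisation, and the new C4 carbinol centre is formed as a mixture that step 12 erases.

Step 11
Reactants: 19 6α-(benzyloxymethoxy)-3,4-secodauc-8-ene-3,4-diol
Product: 20 6α-(benzyloxymethoxy)-3-iodo-3,4-secodauc-8-en-4-ol (both C4 epimers)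
Conditions: I2, PPh3, imidazole, CH2Cl2, 0 °C
Reagents that add atoms: iodine II
Why: Garegg–Samuelsson (Appel-type) iodination runs by SN2 displacement of an alkoxyphosphonium ion and therefore takes the unhindered primary alcohol, the secondary carbinol wedged between isopropyl and C5 being too hindered at 0 °C.

Step 12
Reactants: 20 6α-(benzyloxymethoxy)-3-iodo-3,4-secodauc-8-en-4-ol
Product: 21 1-[(1S,2S,7S)-7-(benzyloxymethoxy)-2-(2-iodoethyl)-2,5-dimethylcyclohept-4-en-1-yl]-2-methylpropan-1-one (isobutyryl cis to the C1 methyl, trans to the iodoethyl chain and to the C6 acetal)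
Conditions: Dess–Martin periodinane, NaHCO3, CH2Cl2, 0 °C → rt
Reagents that add atoms: none
Why: Dess–Martin oxidation works under buffered, near-neutral conditions on hindered secondary alcohols, leaves the primary iodide and the acetal alone and supplies no base that could epimerise C5 or expel the β-alkoxy group.

Step 13
Reactants: 21 iodo ketone
Product: 23 (3R,3aS,4S,8aR)-4-(benzyloxymethoxy)-6,8a-dimethyl-3-(propan-2-yl)-1,2,3,3a,4,5,8,8a-octahydroazulen-3-ol, via alkylsamarium 22 (not isolated)
Conditions: SmI2 (0.1 M in THF, 3 equiv), NiI2 (2 mol %), THF, 0 °C, slow addition of 21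
Reagents that add atoms: none
Why: Divalent samarium, with zerovalent nickel formed from NiI2 relaying the electron transfer, reduces the primary C–I bond to the radical and on to the alkylsamarium 22 faster than it touches the hindered dialkyl ketone, and this carbanion equivalent adds to the C4 carbonyl; the closest known reaction type is the samarium diiodide-mediated intramolecular Barbier cyclisation of ω-iodoalkyl ketones. The cyclopentane closes in the 5-exo-trig mode, C3 attacking the carbonyl carbon whose C=O bond stays outside the new ring, and the trans ring fusion is already fixed by C1 and C5. The new C4 stereocentre is controlled by a six-membered chelate in which trivalent samarium bridges the ketone oxygen and the C6 acetal oxygens, possible because the isobutyryl group and the C6–O bond are trans pseudo-equatorial and gauche; this turns the carbonyl oxygen toward C6 and the isopropyl group toward H5, so that C3 reaches only the face that leaves the hydroxyl β, cis to C6 and to the C1 methyl. Sterics point the same way, since the other rotamer would press the isopropyl group against C6. The step needs chemoselectivity for C–I over C=O reduction and must not lose the β-alkoxy group, which is secured by the absence of a proton source and of strong base, by leaving out HMPA and by the short reaction at 0 °C.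

Step 14
Reactants: 23 Barbier product
Product: 24 jaeschkeanadiol, (3R,3aS,4S,8aR)-6,8a-dimethyl-3-(propan-2-yl)-1,2,3,3a,4,5,8,8a-octahydroazulene-3,4-diol
Conditions: Li, NH3(l)/THF, −78 °C; NH4Cl
Reagents that add atoms: none
Why: Dissolving-metal (Birch-type) cleavage of the benzylic C–O bond leaves a hemiformal that loses formaldehyde on work-up, isolated trisubstituted alkenes and tertiary alcohols are inert, and no acid is present that could ionise C4 or tie O4 and O6 into a cyclic formal.

Step 15
Reactants: 24 jaeschkeanadiol; 25 3,4-dimethoxybenzoyl chloride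
Product: 26 (3R,3aS,4S,8aR)-3-hydroxy-6,8a-dimethyl-3-(propan-2-yl)-1,2,3,3a,4,5,8,8a-octahydroazulen-4-yl 3,4-dimethoxybenzoate (target)
Conditions: Et3N, DMAP (20 mol %), CH2Cl2, rt → 40 °C
Reagents that add atoms: none
Why: DMAP-catalysed acylation (nucleophilic catalysis) esterifies the secondary C6 hydroxyl with retention, while the tertiary C4 hydroxyl flanked by isopropyl is too hindered to react.

Compound list
1 | pent-1-en-4-yne | C#CCC=C | starting material
2 | dimethyl[(1E)-2-methylpenta-1,4-dien-1-yl]alane | C[Al](C)/C=C(C)/CC=C | intermediate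
3 | lithium butyl(dimethyl)[(1E)-2-methylpenta-1,4-dien-1-yl]aluminate | [Li+].CCCC[Al-](C)(C)/C=C(C)/CC=C | intermediate
4 | (2E)-3-methylhexa-2,5-dien-1-ol | OC/C=C(C)/CC=C | intermediate
5 | ethyl (3R)-4-chloro-3-hydroxybutanoate | CCOC(=O)C[C@@H](O)CCl | starting material
6 | ethyl [(2R)-oxiran-2-yl]acetate | CCOC(=O)C[C@@H]1CO1 | intermediate
7 | isopropenylmagnesium bromide | CC(=C)[Mg]Br | starting material
8 | ethyl (3S)-3-hydroxy-5-methylhex-5-enoate | CCOC(=O)C[C@@H](O)CC(C)=C | intermediate
9 | (2E)-3-methylhexa-2,5-dien-1-yl (3S)-3-hydroxy-5-methylhex-5-enoate | C=CC/C(C)=C/COC(=O)C[C@@H](O)CC(C)=C | intermediate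
10 | dilithium alkoxide Z(O)-enolate of 9 (chelated dianion) | [Li+].[Li+].[O-]/C(OC/C=C(C)/CC=C)=C\[C@@H]([O-])CC(C)=C | intermediate
11 | (2S,3S)-3-hydroxy-5-methyl-2-[(3S)-3-methylhexa-1,5-dien-3-yl]hex-5-enoic acid | OC(=O)[C@H]([C@@H](O)CC(C)=C)[C@](C)(C=C)CC=C | intermediate
12 | benzyloxymethyl (2S,3S)-3-(benzyloxymethoxy)-5-methyl-2-[(3S)-3-methylhexa-1,5-dien-3-yl]hex-5-enoate | O=C(OCOCc1ccccc1)[C@H]([C@@H](OCOCc1ccccc1)CC(C)=C)[C@](C)(C=C)CC=C | intermediate
13 | benzyloxymethyl (1S,2S,7S)-7-(benzyloxymethoxy)-2-ethenyl-2,5-dimethylcyclohept-4-ene-1-carboxylate | CC1=CC[C@@](C)(C=C)[C@H](C(=O)OCOCc2ccccc2)[C@@H](OCOCc2ccccc2)C1 | intermediate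
14 | B-alkyl-9-borabicyclo[3.3.1]nonane from 13 (boron on the terminal carbon of the former vinyl group) | CC1=CC[C@@](C)(CCB2C3CCCC2CCC3)[C@H](C(=O)OCOCc2ccccc2)[C@@H](OCOCc2ccccc2)C1 | intermediate
15 | benzyloxymethyl (1S,2S,7S)-7-(benzyloxymethoxy)-2-(2-hydroxyethyl)-2,5-dimethylcyclohept-4-ene-1-carboxylate | CC1=CC[C@@](C)(CCO)[C@H](C(=O)OCOCc2ccccc2)[C@@H](OCOCc2ccccc2)C1 | intermediate
16 | (4aS,9S,9aS)-9-(benzyloxymethoxy)-4a,7-dimethyl-4,4a,5,8,9,9a-hexahydrocyclohepta[c]pyran-1(3H)-one | CC1=CC[C@@]2(C)CCOC(=O)[C@@H]2[C@@H](OCOCc3ccccc3)C1 | intermediate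
17 | (4aS,9S,9aS)-9-(benzyloxymethoxy)-4a,7-dimethyl-1,3,4,4a,5,8,9,9a-octahydrocyclohepta[c]pyran-1-ol (anomers) | CC1=CC[C@@]2(C)CCOC(O)[C@@H]2[C@@H](OCOCc3ccccc3)C1 | intermediate
18 | isopropylmagnesium chloride | CC(C)[Mg]Cl | starting material
19 | 6α-(benzyloxymethoxy)-3,4-secodauc-8-ene-3,4-diol (C4 epimers) | CC1=CC[C@@](C)(CCO)[C@H](C(O)C(C)C)[C@@H](OCOCc2ccccc2)C1 | intermediate
20 | 6α-(benzyloxymethoxy)-3-iodo-3,4-secodauc-8-en-4-ol (C4 epimers) | CC1=CC[C@@](C)(CCI)[C@H](C(O)C(C)C)[C@@H](OCOCc2ccccc2)C1 | intermediate
21 | 1-[(1S,2S,7S)-7-(benzyloxymethoxy)-2-(2-iodoethyl)-2,5-dimethylcyclohept-4-en-1-yl]-2-methylpropan-1-one | CC1=CC[C@@](C)(CCI)[C@H](C(=O)C(C)C)[C@@H](OCOCc2ccccc2)C1 | intermediate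
22 | alkylsamarium diiodide from 21 | CC1=CC[C@@](C)(CC[Sm](I)I)[C@H](C(=O)C(C)C)[C@@H](OCOCc2ccccc2)C1 | intermediate
23 | (3R,3aS,4S,8aR)-4-(benzyloxymethoxy)-6,8a-dimethyl-3-(propan-2-yl)-1,2,3,3a,4,5,8,8a-octahydroazulen-3-ol | CC1=CC[C@@]2(C)CC[C@@](O)(C(C)C)[C@@H]2[C@@H](OCOCc3ccccc3)C1 | intermediate
24 | jaeschkeanadiol, (3R,3aS,4S,8aR)-6,8a-dimethyl-3-(propan-2-yl)-1,2,3,3a,4,5,8,8a-octahydroazulene-3,4-diol | CC1=CC[C@@]2(C)CC[C@@](O)(C(C)C)[C@@H]2[C@@H](O)C1 | intermediate
25 | 3,4-dimethoxybenzoyl chloride | COc1ccc(C(=O)Cl)cc1OC | starting material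
26 | (3R,3aS,4S,8aR)-3-hydroxy-6,8a-dimethyl-3-(propan-2-yl)-1,2,3,3a,4,5,8,8a-octahydroazulen-4-yl 3,4-dimethoxybenzoate | COc1ccc(C(=O)O[C@H]2CC(C)=CC[C@@]3(C)CC[C@@](O)(C(C)C)[C@H]23)cc1OC | target

Total step count: 15. Longest linear sequence: 14 (steps 2 to 15; step 1 is the side branch).

Steps most likely to fail

Step 13 (key step).
- What may go wrong: the alkylsamarium may be protonated before it cyclises (net deiodination), the ketone may be reduced first, or the chelate may not form, which would erode facial selectivity at C4.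
- Fallback: close the ring as a ketone and bring in isopropyl last. It sets out from lactone 16. Aminolysis with MeNH(OMe)·HCl and Me3Al gives the hydroxy Weinreb amide F1. Garegg–Samuelsson iodination gives the iodo Weinreb amide F2. Iodine–lithium exchange with t-BuLi (Et2O/pentane, −78 °C) is followed by intramolecular acylation to the trans-hydroazulenone F3. The organocerium reagent from 18 and CeCl3 then adds from the α face, opposite the C1 methyl and C6, and the route is rejoined at 23.

Step 5.
- What may go wrong: the dianion may fragment by retro-aldol or ketene-type decomposition on warming, or chelate control may be incomplete, so that the allyl unit reaches both enolate faces.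
- Fallback: replace substrate control by reagent control. It sets out from 9. Silylation (Et3SiCl, imidazole) gives the triethylsilyl ether F4. This is enolised softly with a tertiary amine and a chiral B-bromodiazaborolidine, made from BBr3 and the bis(3,5-bis(trifluoromethyl)benzenesulfonamide) of 1,2-diphenylethane-1,2-diamine (the enantiomer matched to C6). The amine and solvent regime that delivers the Z(O) boron enolate is used. The enantioselective boron-enolate Ireland–Claisen rearrangement gives the silyloxy acid F5. AcOH/THF/H2O removes the silyl group and the route is rejoined at 11.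

Step 10.
- What may go wrong: β-hydride transfer from the secondary Grignard reagent would reduce the aldehyde form, or enolisation would be followed by loss of the C6 alkoxy group.
- Fallback: use an sp2 nucleophile and adjust the oxidation level afterwards. It sets out from lactol 17. Isopropenylmagnesium bromide 7 gives the allylic diol F6. MnO2 oxidises only the allylic carbinol, to the hydroxy enone F7. Conjugate reduction with [(Ph3P)CuH]6 gives the hydroxy ketone F8. Garegg–Samuelsson iodination of its primary alcohol rejoins the route at 21, bypassing 19 and 20.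

Further compounds
F1 | step 13 | (1S,2S,7S)-7-(benzyloxymethoxy)-2-(2-hydroxyethyl)-N-methoxy-N,2,5-trimethylcyclohept-4-ene-1-carboxamide | CC1=CC[C@@](C)(CCO)[C@H](C(=O)N(C)OC)[C@@H](OCOCc2ccccc2)C1
F2 | step 13 | (1S,2S,7S)-7-(benzyloxymethoxy)-2-(2-iodoethyl)-N-methoxy-N,2,5-trimethylcyclohept-4-ene-1-carboxamide | CC1=CC[C@@](C)(CCI)[C@H](C(=O)N(C)OC)[C@@H](OCOCc2ccccc2)C1
F3 | step 13 | (3aS,4S,8aR)-4-(benzyloxymethoxy)-6,8a-dimethyl-1,3a,4,5,8,8a-hexahydroazulen-3(2H)-one | CC1=CC[C@@]2(C)CCC(=O)[C@@H]2[C@@H](OCOCc3ccccc3)C1
F4 | step 5 | (2E)-3-methylhexa-2,5-dien-1-yl (3S)-5-methyl-3-(triethylsilyloxy)hex-5-enoate | C=CC/C(C)=C/COC(=O)C[C@@H](O[Si](CC)(CC)CC)CC(C)=C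
F5 | step 5 | (2S,3S)-5-methyl-2-[(3S)-3-methylhexa-1,5-dien-3-yl]-3-(triethylsilyloxy)hex-5-enoic acid | OC(=O)[C@H]([C@@H](O[Si](CC)(CC)CC)CC(C)=C)[C@](C)(C=C)CC=C
F6 | step 10 | 6α-(benzyloxymethoxy)-3,4-secodauca-8,11-diene-3,4-diol (C4 epimers) | CC1=CC[C@@](C)(CCO)[C@H](C(O)C(C)=C)[C@@H](OCOCc2ccccc2)C1
F7 | step 10 | 6α-(benzyloxymethoxy)-3-hydroxy-3,4-secodauca-8,11-dien-4-one | CC1=CC[C@@](C)(CCO)[C@H](C(=O)C(C)=C)[C@@H](OCOCc2ccccc2)C1
F8 | step 10 | 6α-(benzyloxymethoxy)-3-hydroxy-3,4-secodauc-8-en-4-one | CC1=CC[C@@](C)(CCO)[C@H](C(=O)C(C)C)[C@@H](OCOCc2ccccc2)C1
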